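The quinone ring (C1–C4, C4a, C8a; naphthalene numbering), para-dioxygenated at C1/C4 with the side chain on C2 and hydrogen on C3, is read as an oxidised 4-methoxy-1-naphthol and made by a Dötz benzannulation. A zerovalent chromium carbene complex of hydroquinone bis-MOM ether carries C4, C4a and C8a and, as a CO ligand, C1. The terminal alkyne (R)-6-methylhept-5-en-1-yn-3-yl butanoate carries C2, C3 and the finished side chain. One operation forges C3–C4 and C1–C8a (and, through CO insertion, C1–C2); oxidative work-up gives the quinone, and MOM removal gives the target. The stereocentre comes from asymmetric transfer hydrogenation of an ynone.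

Key step: step 7

Remark: the target is taken as drawn, the (R)-configured butanoate ester of shikonin; its two naphthazarin tautomers (quinone in either ring) are one compound, so the last step delivers the drawn structure.

Step 1
Reactants: 1 4-methylpent-3-enoic acid
Product: 3 N-methoxy-N,4-dimethylpent-3-enamide, via acyl imidazole 2 (not isolated)
Conditions: 1,1'-carbonyldiimidazole, CH2Cl2, 0 → 25 °C; then MeNH(OMe)·HCl, 25 °C
Reagents that add atoms: N,O-dimethylhydroxylamine hydrochloride, CNOC.Cl
Why: Acyl imidazole formation followed by aminolysis (Weinreb amide synthesis) runs under neutral conditions that should keep the β,γ-double bond out of conjugation.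

Step 2
Reactants: 3 N-methoxy-N,4-dimethylpent-3-enamide; 4 ethynyl(trimethyl)silane
Product: 6 6-methyl-1-(trimethylsilyl)hept-5-en-1-yn-3-one, via lithium acetylide 5 (not isolated)
Conditions: 4, n-BuLi, THF, −78 °C; then 3, −78 → −30 °C; AcOH quench at −78 °C
Reagents that add atoms: none
Why: Weinreb ketone synthesis, in which the chelated tetrahedral lithium adduct survives until the cold acidic quench, so the acetylide should add only once and the doubly activated C4 methylene should not isomerise.

Step 3
Reactants: 6 6-methyl-1-(trimethylsilyl)hept-5-en-1-yn-3-one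
Product: 8 (3R)-6-methylhept-5-en-1-yn-3-ol, via silyl alkynol 7 (not isolated)
Conditions: Ru[(R,R)-TsNCHPhCHPhNH](η6-p-cymene) (0.5 mol %), i-PrOH, 25 °C; then K2CO3, MeOH, 25 °C
Reagents that add atoms: none
Why: Noyori asymmetric transfer hydrogenation of an α,β-acetylenic ketone, in which the bifunctional Ru–H/N–H catalyst delivers hydride and proton through a six-membered transition state with the alkynyl group in the place usually taken by an aryl group, so the (R,R)-catalyst should set the (R)-carbinol under base-free conditions, after which K2CO3/MeOH protodesilylates the alkyne without touching the stereocentre.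

Step 4
Reactants: 8 (3R)-6-methylhept-5-en-1-yn-3-ol
Product: 9 (3R)-6-methylhept-5-en-1-yn-3-yl butanoate
Conditions: (n-PrCO)2O, Et3N, DMAP (cat.), CH2Cl2, 0 → 25 °C
Reagents that add atoms: butanoic anhydride, CCCC(=O)OC(=O)CCC
Why: DMAP-catalysed acyl transfer esterifies the secondary propargylic alcohol at oxygen, so the C–O bond and the (R) configuration are retained and the butanoate serves from here on as protecting group and as part of the target.

Step 5
Reactants: 10 hydroquinone
Product: 11 1,4-bis(methoxymethoxy)benzene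
Conditions: MOMCl, i-Pr2NEt, DMF, 0 → 25 °C
Reagents that add atoms: chloromethyl methyl ether, COCCl
Why: Double O-alkylation of the phenol with an α-chloro ether (Williamson-type) installs MOM groups that direct metalation, should survive organolithium and chromium chemistry, and can later be removed without hydrogenolysis or strong acid.

Step 6
Reactants: 11 1,4-bis(methoxymethoxy)benzene
Product: 14 pentacarbonyl{[2,5-bis(methoxymethoxy)phenyl](methoxy)methylidene}chromium, via aryllithium 12 (not isolated), via lithium acylchromate 13 (not isolated)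
Conditions: n-BuLi, TMEDA, THF, −78 → 0 °C; Cr(CO)6, 0 → 25 °C; evaporate; Me3OBF4, CH2Cl2, 0 °C
Reagents that add atoms: hexacarbonylchromium, O=C=[Cr](=C=O)(=C=O)(=C=O)(=C=O)=C=O; trimethyloxonium tetrafluoroborate, C[O+](C)C.F[B-](F)(F)F
Why: Directed ortho-metalation (all four ring positions are equivalent and ortho to an OMOM group), addition of the aryllithium to a CO ligand of Cr(CO)6 and O-methylation of the acylchromate with a Meerwein salt is the standard Fischer carbene synthesis.

Step 7
Reactants: 14 pentacarbonyl{[2,5-bis(methoxymethoxy)phenyl](methoxy)methylidene}chromium; 9 (3R)-6-methylhept-5-en-1-yn-3-yl butanoate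
Product: 16 (1R)-1-[5,8-bis(methoxymethoxy)-1,4-dioxo-1,4-dihydronaphthalen-2-yl]-4-methylpent-3-en-1-yl butanoate, via methoxynaphthol 15 (not isolated)
Conditions: THF (0.05 M), 50 °C, argon; then (NH4)2Ce(NO3)6, MeCN–H2O, 0 °C
Reagents that add atoms: water, O
Why: Thermal loss of one CO from 14 lets the alkyne coordinate and insert into the Cr=C bond with its terminal CH bonding to the carbene carbon (C3–C4), the η3-vinylcarbene inserts CO at the substituted carbon to give an η4-vinylketene (C1–C2), and the ketene carbon closes onto the free ortho carbon of the aryl ring (C1–C8a) before tautomerising to the Cr(CO)3-bound 4-methoxy-1-naphthol 15. This is the Dötz benzannulation of an aryl(alkoxy)carbene chromium complex with a terminal alkyne, a formal [3+2+1] union. The single new ring (C1–C4, C4a, C8a) closes by thermal 6π-electrocyclisation of the dienylketene onto the arene, followed by enolisation. No stereocentre is created, and the propargylic C–O centre lies outside the reacting π-system, so its (R) configuration should be carried through unchanged. The step needs CO insertion to win over indene or furan formation and needs the bulky alkyne substituent next to the CO-derived carbon, which a terminal alkyne, an ethereal solvent, moderate temperature and high dilution should secure; because both oxygens of the other ring carry the same MOM group, even the minor insertion regioisomer would give the same quinone. Tetravalent cerium then strips the chromium and oxidises only the electron-rich p-methoxynaphthol ring to the quinone, water supplying the C4 oxygen and methanol being lost, while the acceptor-flanked bis-MOM ring, the alkene and the ester should stay intact.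

Step 8
Reactants: 16 (1R)-1-[5,8-bis(methoxymethoxy)-1,4-dioxo-1,4-dihydronaphthalen-2-yl]-4-methylpent-3-en-1-yl butanoate
Product: 17 butylshikonin, (1R)-1-(5,8-dihydroxy-1,4-dioxo-1,4-dihydronaphthalen-2-yl)-4-methylpent-3-en-1-yl butanoate
Conditions: MgBr2·OEt2, CH2Cl2–Et2O, 0 → 25 °C; aqueous NH4Cl work-up
Reagents that add atoms: none
Why: Chelation-controlled Lewis-acid cleavage of acetals, in which each peri-OMOM oxygen and the neighbouring quinone carbonyl bind magnesium in a six-membered chelate, so bromide should open both MOM groups without Brønsted acid and leave the ester, the trisubstituted alkene and the stereocentre (its C–O bond is deactivated toward ionisation by the quinone) untouched.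

Compound list
1 | 4-methylpent-3-enoic acid | CC(C)=CCC(=O)O | starting material
2 | 1-(1H-imidazol-1-yl)-4-methylpent-3-en-1-one | CC(C)=CCC(=O)n1ccnc1 | intermediate
3 | N-methoxy-N,4-dimethylpent-3-enamide | CC(C)=CCC(=O)N(C)OC | intermediate
4 | ethynyl(trimethyl)silane | C#C[Si](C)(C)C | starting material
5 | lithium (trimethylsilyl)acetylide | [Li]C#C[Si](C)(C)C | intermediate
6 | 6-methyl-1-(trimethylsilyl)hept-5-en-1-yn-3-one | CC(C)=CCC(=O)C#C[Si](C)(C)C | intermediate
7 | (3R)-6-methyl-1-(trimethylsilyl)hept-5-en-1-yn-3-ol | O[C@H](CC=C(C)C)C#C[Si](C)(C)C | intermediate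
8 | (3R)-6-methylhept-5-en-1-yn-3-ol | O[C@H](CC=C(C)C)C#C | intermediate
9 | (3R)-6-methylhept-5-en-1-yn-3-yl butanoate | CCCC(=O)O[C@H](CC=C(C)C)C#C | intermediate
10 | hydroquinone (benzene-1,4-diol) | Oc1ccc(O)cc1 | starting material
11 | 1,4-bis(methoxymethoxy)benzene | COCOc1ccc(OCOC)cc1 | intermediate
12 | [2,5-bis(methoxymethoxy)phenyl]lithium | [Li]c1cc(OCOC)ccc1OCOC | intermediate
13 | lithium pentacarbonyl{[2,5-bis(methoxymethoxy)phenyl](oxido)methylidene}chromate | [Li+].[O-]C(=[Cr](=C=O)(=C=O)(=C=O)(=C=O)=C=O)c1cc(OCOC)ccc1OCOC | intermediate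
14 | pentacarbonyl{[2,5-bis(methoxymethoxy)phenyl](methoxy)methylidene}chromium | COC(=[Cr](=C=O)(=C=O)(=C=O)(=C=O)=C=O)c1cc(OCOC)ccc1OCOC | intermediate
15 | (1R)-1-[1-hydroxy-4-methoxy-5,8-bis(methoxymethoxy)naphthalen-2-yl]-4-methylpent-3-en-1-yl butanoate (formed as its tricarbonylchromium complex) | CCCC(=O)O[C@H](CC=C(C)C)c1cc(OC)c2c(OCOC)ccc(OCOC)c2c1O | intermediate
16 | (1R)-1-[5,8-bis(methoxymethoxy)-1,4-dioxo-1,4-dihydronaphthalen-2-yl]-4-methylpent-3-en-1-yl butanoate | CCCC(=O)O[C@H](CC=C(C)C)C1=CC(=O)c2c(OCOC)ccc(OCOC)c2C1=O | intermediate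
17 | butylshikonin, (1R)-1-(5,8-dihydroxy-1,4-dioxo-1,4-dihydronaphthalen-2-yl)-4-methylpent-3-en-1-yl butanoate | CCCC(=O)O[C@H](CC=C(C)C)C1=CC(=O)c2c(O)ccc(O)c2C1=O | target

Total step count: 8. Longest linear sequence: 6 steps (steps 1, 2, 3, 4, 7, 8); the carbene branch (steps 5, 6) joins at step 7.

Steps most likely to fail

1. Step 7 (key step). After alkyne insertion the chromium vinylcarbene may cyclise without CO insertion (indene or furan formation). Chelation of the ortho-OMOM oxygen and of the propargylic ester to chromium would favour this, and the acyloxy group may ionise at the metal. The fallback sets out from 3 and takes the bicyclic core ready-made instead of building it.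
   - Commercial 5,8-dihydroxy-1,4-naphthoquinone is reduced (Na2S2O4, H2O–EtOAc) to naphthalene-1,4,5,8-tetrol F1.
   - Alkylation (NaH, MOMCl, DMF) gives 1,4,5,8-tetrakis(methoxymethoxy)naphthalene F2.
   - Ortho-lithiation (n-BuLi, TMEDA, THF, 0 °C) gives [1,4,5,8-tetrakis(methoxymethoxy)naphthalen-2-yl]lithium F3.
   - Acylation of F3 by 3 gives 4-methyl-1-[1,4,5,8-tetrakis(methoxymethoxy)naphthalen-2-yl]pent-3-en-1-one F4.
   - Reduction with (+)-Ipc2BCl (THF, −25 °C) should give (1R)-4-methyl-1-[1,4,5,8-tetrakis(methoxymethoxy)naphthalen-2-yl]pent-3-en-1-ol F5.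
   - Esterification as in step 4 gives (1R)-4-methyl-1-[1,4,5,8-tetrakis(methoxymethoxy)naphthalen-2-yl]pent-3-en-1-yl butanoate F6.
   - (NH4)2Ce(NO3)6 in MeCN–H2O at 0 °C then oxidises one of the two tetraoxygenated rings. This should give 16 together with its ring isomer (1R)-1-[1,4-bis(methoxymethoxy)-5,8-dioxo-5,8-dihydronaphthalen-2-yl]-4-methylpent-3-en-1-yl butanoate F7.
   - Because the two naphthazarin tautomers are one compound, both converge on 17 in step 8. The fallback comes back to the route at 16.

2. Step 8. The two acetals may open incompletely. With more forcing Lewis or Brønsted acid the butanoate may be lost, bromide may add to the quinone, and the trisubstituted alkene may be captured by the released methoxymethyl cation. The fallback sets out from 10 and exchanges the phenol protecting group for one removed by fluoride.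
   - Hydroquinone 10 is alkylated with 2-(trimethylsilyl)ethoxymethyl chloride (i-Pr2NEt, DMF) to 1,4-bis{[2-(trimethylsilyl)ethoxy]methoxy}benzene F8.
   - As in step 6, F8 is lithiated to (2,5-bis{[2-(trimethylsilyl)ethoxy]methoxy}phenyl)lithium F9.
   - F9 is converted through lithium pentacarbonyl[(2,5-bis{[2-(trimethylsilyl)ethoxy]methoxy}phenyl)(oxido)methylidene]chromate F10 into pentacarbonyl[(2,5-bis{[2-(trimethylsilyl)ethoxy]methoxy}phenyl)(methoxy)methylidene]chromium F11.
   - Benzannulation with 9 and oxidative work-up as in step 7 should give, through (1R)-1-(1-hydroxy-4-methoxy-5,8-bis{[2-(trimethylsilyl)ethoxy]methoxy}naphthalen-2-yl)-4-methylpent-3-en-1-yl butanoate F12, the quinone (1R)-1-(1,4-dioxo-5,8-bis{[2-(trimethylsilyl)ethoxy]methoxy}-1,4-dihydronaphthalen-2-yl)-4-methylpent-3-en-1-yl butanoate F13.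
   - Bu4NF buffered with AcOH (THF, 0 °C) then removes both groups by fluoride-triggered fragmentation. The fallback comes back to the route at 17.

3. Step 3. The C5=C6 double bond of 6 may migrate into conjugation with the ketone before hydride transfer. Enantiomeric purity may also erode through reversible hydrogen transfer, or through binding of the terminal alkyne to ruthenium during the telescoped desilylation. The fallback sets out from 5 and makes the stereocentre by C–C bond formation instead of ketone reduction.
   - Lithium acetylide 5 is formylated with DMF (THF, −78 °C; aqueous KH2PO4) to 3-(trimethylsilyl)prop-2-ynal F14.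
   - Brown allylation with (+)-Ipc2B(allyl) (Et2O, −78 °C; NaOH, H2O2), the reagent enantiomer expected to give the R carbinol, leads to (3R)-1-(trimethylsilyl)hex-5-en-1-yn-3-ol F15.
   - Cross-metathesis with 2-methyl-2-butene (second-generation Grubbs catalyst, neat alkene, 25 °C) converts the allyl group into the prenyl group and gives 7.
   - 7 is desilylated with K2CO3/MeOH as in the second half of step 3. The fallback comes back to the route at 7.

Further compounds
F1 | step 7 | naphthalene-1,4,5,8-tetrol | Oc1ccc(O)c2c(O)ccc(O)c12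
F2 | step 7 | 1,4,5,8-tetrakis(methoxymethoxy)naphthalene | COCOc1ccc(OCOC)c2c(OCOC)ccc(OCOC)c12
F3 | step 7 | [1,4,5,8-tetrakis(methoxymethoxy)naphthalen-2-yl]lithium | [Li]c1cc(OCOC)c2c(OCOC)ccc(OCOC)c2c1OCOC
F4 | step 7 | 4-methyl-1-[1,4,5,8-tetrakis(methoxymethoxy)naphthalen-2-yl]pent-3-en-1-one | CC(C)=CCC(=O)c1cc(OCOC)c2c(OCOC)ccc(OCOC)c2c1OCOC
F5 | step 7 | (1R)-4-methyl-1-[1,4,5,8-tetrakis(methoxymethoxy)naphthalen-2-yl]pent-3-en-1-ol | O[C@H](CC=C(C)C)c1cc(OCOC)c2c(OCOC)ccc(OCOC)c2c1OCOC
F6 | step 7 | (1R)-4-methyl-1-[1,4,5,8-tetrakis(methoxymethoxy)naphthalen-2-yl]pent-3-en-1-yl butanoate | CCCC(=O)O[C@H](CC=C(C)C)c1cc(OCOC)c2c(OCOC)ccc(OCOC)c2c1OCOC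
F7 | step 7 | (1R)-1-[1,4-bis(methoxymethoxy)-5,8-dioxo-5,8-dihydronaphthalen-2-yl]-4-methylpent-3-en-1-yl butanoate | CCCC(=O)O[C@H](CC=C(C)C)c1cc(OCOC)c2C(=O)C=CC(=O)c2c1OCOC
F8 | step 8 | 1,4-bis{[2-(trimethylsilyl)ethoxy]methoxy}benzene | C[Si](C)(C)CCOCOc1ccc(OCOCC[Si](C)(C)C)cc1
F9 | step 8 | (2,5-bis{[2-(trimethylsilyl)ethoxy]methoxy}phenyl)lithium | [Li]c1cc(OCOCC[Si](C)(C)C)ccc1OCOCC[Si](C)(C)C
F10 | step 8 | lithium pentacarbonyl[(2,5-bis{[2-(trimethylsilyl)ethoxy]methoxy}phenyl)(oxido)methylidene]chromate | [Li+].[O-]C(=[Cr](=C=O)(=C=O)(=C=O)(=C=O)=C=O)c1cc(OCOCC[Si](C)(C)C)ccc1OCOCC[Si](C)(C)C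
F11 | step 8 | pentacarbonyl[(2,5-bis{[2-(trimethylsilyl)ethoxy]methoxy}phenyl)(methoxy)methylidene]chromium | COC(=[Cr](=C=O)(=C=O)(=C=O)(=C=O)=C=O)c1cc(OCOCC[Si](C)(C)C)ccc1OCOCC[Si](C)(C)C
F12 | step 8 | (1R)-1-(1-hydroxy-4-methoxy-5,8-bis{[2-(trimethylsilyl)ethoxy]methoxy}naphthalen-2-yl)-4-methylpent-3-en-1-yl butanoate | CCCC(=O)O[C@H](CC=C(C)C)c1cc(OC)c2c(OCOCC[Si](C)(C)C)ccc(OCOCC[Si](C)(C)C)c2c1O
F13 | step 8 | (1R)-1-(1,4-dioxo-5,8-bis{[2-(trimethylsilyl)ethoxy]methoxy}-1,4-dihydronaphthalen-2-yl)-4-methylpent-3-en-1-yl butanoate | CCCC(=O)O[C@H](CC=C(C)C)C1=CC(=O)c2c(OCOCC[Si](C)(C)C)ccc(OCOCC[Si](C)(C)C)c2C1=O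
F14 | step 3 | 3-(trimethylsilyl)prop-2-ynal | O=CC#C[Si](C)(C)C
F15 | step 3 | (3R)-1-(trimethylsilyl)hex-5-en-1-yn-3-ol | O[C@H](CC=C)C#C[Si](C)(C)C
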